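## Retrosynthetic overview

- Gentiside C is the (S)-14-methylhexadecyl ester of 2,3-dihydroxybenzoic acid. I disconnect the ester by lipase-catalysed transesterification into methyl 2,3-dihydroxybenzoate and (S)-14-methylhexadecan-1-ol.
- The long-chain alcohol is disconnected at the C12–C13 bond by a Cu-catalysed Kumada-type coupling. The partners are (S)-2-methylbutyl tosylate and the Grignard reagent of TBS-protected 12-bromododecanol.
- The only stereocentre comes from Ru–BINAP asymmetric hydrogenation of tiglic acid, and the (S)-2-methylbutanoic acid is then reduced to the alcohol.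
- No ring is formed, because the benzene ring is purchased already carrying the 2,3-diol pattern.
- Assumption: the chain is 14-methylhexadecyl, with 13 CH2 between the ester oxygen and the stereocentre. The given SMILES is (S) by CIP.

## Route

**Step 1**
Reactants: 1, tiglic acid ((2E)-2-methylbut-2-enoic acid)
Product: 2, (S)-2-methylbutanoic acid
Conditions: Ru(OAc)2[(S)-BINAP] (1 mol%), H2 (4 atm), MeOH, 25 °C, 24 h
Reagents that add atoms: dihydrogen, [H][H]
Why: Noyori-type carboxylate-directed asymmetric hydrogenation of an α,β-unsaturated acid; the chiral Ru–diphosphine controls the alkene face and syn H2 delivery creates C2 as (S). The (S)-acid is confirmed by [α]D (positive, neat) and chiral GC, and the BINAP enantiomer is switched if the (R)-acid results.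

**Step 2**
Reactants: 2, (S)-2-methylbutanoic acid
Product: 3, (S)-2-methylbutan-1-ol
Conditions: LiAlH4, Et2O, 0 °C → reflux, 2 h; Fieser work-up
Reagents that add atoms: none
Why: Hydride reduction of a carboxylic acid to the primary alcohol. The stereocentre is never enolised under these conditions and stays (S). The alcohol is volatile (bp 128 °C), so it is carried on as a dried ether solution without evaporating to dryness.

**Step 3**
Reactants: 3, (S)-2-methylbutan-1-ol
Product: 4, (S)-2-methylbutyl 4-methylbenzenesulfonate
Conditions: TsCl, Et3N, DMAP (cat.), CH2Cl2, 0 °C → rt, 12 h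
Reagents that add atoms: p-toluenesulfonyl chloride, Cc1ccc(cc1)S(=O)(=O)Cl
Why: Sulfonylation converts the alcohol into a non-volatile leaving group. Only the O–H reacts, and the stereocentre is β to the oxygen, so its configuration is untouched.

**Step 4**
Reactants: 5, 12-bromododecan-1-ol
Product: 6, tert-butyl[(12-bromododecyl)oxy]dimethylsilane
Conditions: TBSCl, imidazole, CH2Cl2, 0 °C → rt, 6 h
Reagents that add atoms: tert-butyldimethylsilyl chloride, CC(C)(C)[Si](C)(C)Cl
Why: Silyl protection of the primary alcohol makes the bromide compatible with Grignard formation. The starting material is achiral and no stereocentre is involved.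

**Step 5**
Reactants: 6, TBS-protected 12-bromododecanol
Product: 7, [12-(tert-butyldimethylsilyloxy)dodecyl]magnesium bromide
Conditions: Mg turnings, 1,2-dibromoethane (activator), THF, 45 °C → reflux, 2 h; used directly
Reagents that add atoms: magnesium, [Mg]
Why: Oxidative insertion of Mg into a primary alkyl bromide. The TBS ether is inert to Grignard reagents.

**Step 6**
Reactants: 4, (S)-2-methylbutyl tosylate; 7, Grignard reagent (1.5 equiv)
Product: 8, tert-butyldimethyl{[(14S)-14-methylhexadecyl]oxy}silane
Conditions: Li2CuCl4 (5 mol%), THF, −10 °C → rt, 12 h
Reagents that add atoms: none (Li2CuCl4 is catalytic)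
Why: Cu-catalysed Kumada-type SN2 coupling of a primary alkyl Grignard with a primary tosylate forms the C12–C13 bond. Reaction occurs at the CH2, so the β-stereocentre is retained. The priority order (chain > ethyl > methyl) is unchanged, so the label stays (S).

**Step 7**
Reactants: 8, TBS ether
Product: 9, (S)-14-methylhexadecan-1-ol
Conditions: TBAF (1 M in THF), THF, 0 °C → rt, 3 h
Reagents that add atoms: none
Why: Fluoride-mediated Si–O cleavage. The only other product-related impurity, the Grignard homodimer, becomes the very polar C24 diol, so it is easily removed by chromatography at this stage.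

**Step 8**
Reactants: 9, (S)-14-methylhexadecan-1-ol (1 equiv); 10, methyl 2,3-dihydroxybenzoate (3 equiv)
Product: 11, Gentiside C ((S)-14-methylhexadecyl 2,3-dihydroxybenzoate)
Conditions: Novozym 435 (immobilised Candida antarctica lipase B), toluene, 4 Å MS, 60 °C, 72–96 h
Reagents that add atoms: none (MeOH is lost)
Why: The lipase (a hydrolase, EC 3.1.1.3) forms an acyl-enzyme with the methyl ester and transfers it to the primary alcohol. This is a transesterification that leaves the two free phenols untouched, so no protecting groups are needed. Molecular sieves remove MeOH to drive the equilibrium, and no stereocentre is touched.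

## Compound list

1 | tiglic acid, (2E)-2-methylbut-2-enoic acid | C/C=C(\C)/C(=O)O | starting material
2 | (S)-2-methylbutanoic acid | CC[C@H](C)C(=O)O | intermediate
3 | (S)-2-methylbutan-1-ol | CC[C@H](C)CO | intermediate
4 | (S)-2-methylbutyl tosylate | CC[C@H](C)COS(=O)(=O)c1ccc(C)cc1 | intermediate
5 | 12-bromododecan-1-ol | BrCCCCCCCCCCCCO | starting material
6 | tert-butyl[(12-bromododecyl)oxy]dimethylsilane | CC(C)(C)[Si](C)(C)OCCCCCCCCCCCCBr | intermediate
7 | [12-(TBS-oxy)dodecyl]magnesium bromide | CC(C)(C)[Si](C)(C)OCCCCCCCCCCCC[Mg]Br | intermediate
8 | TBS ether of (S)-14-methylhexadecan-1-ol | CC[C@H](C)CCCCCCCCCCCCCO[Si](C)(C)C(C)(C)C | intermediate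
9 | (S)-14-methylhexadecan-1-ol | CC[C@H](C)CCCCCCCCCCCCCO | intermediate
10 | methyl 2,3-dihydroxybenzoate | COC(=O)c1cccc(O)c1O | starting material
11 | Gentiside C | CC[C@H](C)CCCCCCCCCCCCCOC(=O)c1cccc(O)c1O | target

## Totals

Total steps: 8. Longest linear sequence: 6 steps (Steps 1, 2, 3, 6, 7, 8).

## Three steps most likely to fail

1. **Step 8 (lipase transesterification).** The ortho-hydroxyl hydrogen-bonds to the ester and hinders the acyl-enzyme, so conversion may stall.
   Fallback: drop the enzyme and use protecting-group chemistry. Benzylate 10 (BnBr, K2CO3), saponify (LiOH), Steglich-esterify with 9 (EDC, DMAP), then remove the benzyl groups (H2, Pd/C).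
2. **Step 6 (Cu-catalysed sp3–sp3 coupling).** The β-branched tosylate couples slowly, and the Grignard can homocouple or give the alkyl bromide.
   Fallback: build the C12–C13 bond by Wittig olefination then hydrogenation. Convert 3 to the iodide and then the phosphonium salt, olefinate with 12-(TBS-oxy)dodecanal, hydrogenate (H2, Pd/C), then continue to Step 7.
3. **Step 1 (asymmetric hydrogenation).** The ee may be only about 90%, or the wrong enantiomer may form.
   Fallback: make (S)-2-methylbutan-1-ol (3) biocatalytically from (E)-2-methylbut-2-enal. Use an ene-reductase (Old Yellow Enzyme family) with an alcohol dehydrogenase and glucose/GDH/NADP⁺ cofactor recycling. This replaces Steps 1–2.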